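**Retrosynthetic overview**
- 12 ⇒ 10 + 11: the C8–prenyl bond by Stille coupling; 10 ⇒ 8 by iodination of the last free A-ring C–H.
- 8 ⇒ 7 + methanol: the key bond, aryl C6–OMe, made at room temperature by a visible-light Ni/photoredox C–O coupling (new on this kind of substrate).
- 7 ⇒ 5 by 5-OH-directed C6 iodination; 5 ⇒ 1 by acidity-selective 7-O-methylation.
- Rings: none is built. Rings A, B and C and the C2 (S) centre are bought intact in (2S)-naringenin 1; only the A ring is decorated (O7, then C6, then C8), under conditions that never form a phenoxide or open the pyranone.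

Assumption: commercial (2S)-naringenin (CAS 480-41-1) is used as a single enantiomer, its ee checked by chiral HPLC (recrystallised if needed) before use.

**Step 1**
Reactants: 1 (2S)-naringenin; 2 trimethylsilyldiazomethane; 3 methanol
Product: 5 (2S)-sakuranetin, via diazomethane 4 (not isolated)
Conditions: TMSCHN2 (1.2 equiv), MeOH–toluene (1:3), 0 °C → rt
Reagents that add atoms: trimethylsilyldiazomethane, C[Si](C)(C)C=[N+]=[N-]
Why: Acidity-gated diazoalkane O-methylation: methanolysis of 2 releases diazomethane 4, which is protonated only by the vinylogous-acid 7-OH (pKa ≈ 7.5) and not by the 4'-OH (pKa ≈ 10) or the chelated 5-OH at this stoichiometry, so O7 is methylated under base-free conditions that leave C2 (S) untouched.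

**Step 2**
Reactants: 5 (2S)-sakuranetin; 6 benzyltrimethylammonium dichloroiodate
Product: 7 (2S)-6-iodosakuranetin
Conditions: BnMe3N·ICl2 (1.0 equiv), CaCO3 (1.5 equiv), CH2Cl2–MeOH (5:2), rt, dark
Reagents that add atoms: benzyltrimethylammonium dichloroiodate, C[N+](C)(C)Cc1ccccc1.Cl[I-]Cl
Why: Electrophilic aromatic iodination with the dichloroiodate (Kajigaeshi-type) reagent: with only suspended carbonate present the iodine enters ortho to the free chelated 5-OH (C6) rather than at C8, the established preference for 5-hydroxy-7-methoxyflavonoids, the trioxygenated A ring reacts well before the monophenolic B ring at 1.0 equiv, and the near-neutral medium does not touch C2.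

**Step 3**
Reactants: 7 (2S)-6-iodosakuranetin; 3 methanol
Product: 8 (2S)-5,4'-dihydroxy-6,7-dimethoxyflavanone
Conditions: NiBr2·glyme (10 mol%), dtbbpy (12 mol%), [Ir(dF(CF3)ppy)2(dtbbpy)]PF6 (1 mol%), t-BuNH2 (2 equiv), MeOH–MeCN (1:4), 450 nm LEDs, 25 °C, Ar
Reagents that add atoms: methanol, CO
Why: Proposed new method: a Ni/photoredox C(sp2)–O cross-coupling (closest known reaction: Ir/Ni dual-catalysed etherification of aryl halides with alcohols) is applied to a kind of substrate on which it has not been shown, an unprotected 2-iodophenol flanked on both sides and carrying a base-labile benzylic stereocentre; Ni(0) inserts into the weak C6–I bond, methanol in large excess replaces iodide on Ni(II) with t-BuNH2 taking up HI, photo-oxidation to aryl–Ni(III)–OMe triggers C–O reductive elimination, the 5-OH stays locked in its hydrogen bond to C4=O and so neither binds nickel nor competes as a nucleophile, t-BuNH2 (no α-C–H, and too weak a base in MeCN to ionise either phenol) avoids the 4'-phenoxide/quinone-methide ring opening that would racemise C2, and 450 nm light is not absorbed by the flavanone.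

**Step 4**
Reactants: 8 (2S)-5,4'-dihydroxy-6,7-dimethoxyflavanone; 9 N-iodosuccinimide
Product: 10 (2S)-8-iodo-5,4'-dihydroxy-6,7-dimethoxyflavanone
Conditions: NIS (1.05 equiv), MeCN, 0 °C → rt, dark
Reagents that add atoms: N-iodosuccinimide, O=C1CCC(=O)N1I
Why: Electrophilic aromatic iodination: C8 is now the only A-ring C–H and is para to the 5-OH and ortho to two ether oxygens, so one equivalent of NIS reacts there before the B ring under neutral conditions that leave C2 unchanged.

**Step 5**
Reactants: 10 (2S)-8-iodo-5,4'-dihydroxy-6,7-dimethoxyflavanone; 11 tributyl(3-methylbut-2-en-1-yl)stannane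
Product: 12 (2S)-5,4'-dihydroxy-6,7-dimethoxy-8-prenylflavanone (target)
Conditions: 11 (2 equiv), Pd(PPh3)4 (10 mol%), 1,4-dioxane, 90 °C, Ar
Reagents that add atoms: tributyl(3-methylbut-2-en-1-yl)stannane, CCCC[Sn](CCCC)(CCCC)CC=C(C)C
Why: Migita–Kosugi–Stille coupling: oxidative addition into the C8–I bond, transfer of the prenyl group from tin and reductive elimination at the unsubstituted terminus of the η3-prenyl ligand give the linear prenyl group, and the base-free medium tolerates both free phenols and does not epimerise C2, so 12 is obtained as the (2S) enantiomer.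

**Compound list**
1 | (2S)-naringenin, (2S)-5,7-dihydroxy-2-(4-hydroxyphenyl)chroman-4-one | Oc1cc(O)c2c(c1)O[C@H](c1ccc(O)cc1)CC2=O | starting material
2 | trimethylsilyldiazomethane | C[Si](C)(C)C=[N+]=[N-] | starting material
3 | methanol | CO | starting material
4 | diazomethane (formed in the flask, not isolated) | C=[N+]=[N-] | intermediate
5 | (2S)-sakuranetin, (2S)-5-hydroxy-2-(4-hydroxyphenyl)-7-methoxychroman-4-one | COc1cc(O)c2c(c1)O[C@H](c1ccc(O)cc1)CC2=O | intermediate
6 | benzyltrimethylammonium dichloroiodate | C[N+](C)(C)Cc1ccccc1.Cl[I-]Cl | starting material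
7 | (2S)-6-iodosakuranetin, (2S)-5-hydroxy-2-(4-hydroxyphenyl)-6-iodo-7-methoxychroman-4-one | COc1c(I)c(O)c2c(c1)O[C@H](c1ccc(O)cc1)CC2=O | intermediate
8 | (2S)-5,4'-dihydroxy-6,7-dimethoxyflavanone, (2S)-5-hydroxy-2-(4-hydroxyphenyl)-6,7-dimethoxychroman-4-one | COc1c(OC)c(O)c2c(c1)O[C@H](c1ccc(O)cc1)CC2=O | intermediate
9 | N-iodosuccinimide | O=C1CCC(=O)N1I | starting material
10 | (2S)-8-iodo-5,4'-dihydroxy-6,7-dimethoxyflavanone, (2S)-5-hydroxy-2-(4-hydroxyphenyl)-8-iodo-6,7-dimethoxychroman-4-one | COc1c(OC)c(O)c2c(c1I)O[C@H](c1ccc(O)cc1)CC2=O | intermediate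
11 | tributyl(3-methylbut-2-en-1-yl)stannane (prenyltributyltin) | CCCC[Sn](CCCC)(CCCC)CC=C(C)C | starting material
12 | (2S)-5-hydroxy-2-(4-hydroxyphenyl)-6,7-dimethoxy-8-(3-methylbut-2-en-1-yl)chroman-4-one, CNP0104932.1 | COc1c(O)c2c(c(CC=C(C)C)c1OC)O[C@H](c1ccc(O)cc1)CC2=O | target

**Totals**
Total step count: 5. Longest linear sequence: 5 steps (1 → 5 → 7 → 8 → 10 → 12). The ee is checked by chiral HPLC after steps 3 and 5.

**Steps most likely to fail**

Step 3 (the proposed new step). The doubly flanked C6–I may couple slowly, so that protodeiodination back to 5 (which can be re-iodinated) or oxidation of a phenol by the excited photocatalyst wins. The fallback uses known chemistry only, sets out from 7 and comes back at 8. The 4'-OH of 7 is silylated (TBSCl, imidazole, DMF, 0 °C; the chelated 5-OH does not react) to give (2S)-4'-O-TBS-6-iodosakuranetin F1. Miyaura borylation (B2pin2, XPhos Pd G2, KOAc, dioxane, 80 °C) gives the 6-pinacolboronate F2. Oxidation (H2O2, THF–pH 7 buffer, 0 °C) gives (2S)-4'-O-TBS-5,6-dihydroxy-7-methoxyflavanone F3. TMSCHN2 with i-Pr2NEt in MeOH–MeCN methylates the free 6-OH but not the chelated 5-OH and gives (2S)-4'-O-TBS-5-hydroxy-6,7-dimethoxyflavanone F4. Buffered TBAF/AcOH in THF at 0 °C removes the silyl group and returns 8.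

Step 5. Oxidative addition and tin-to-palladium transfer at the hindered, electron-rich C8–I may be slow, and some γ-coupling (reverse prenyl) or protodeiodination is possible. The fallback drops cross-coupling for a sigmatropic route, sets out from 8 and comes back at 12. TIPSCl/imidazole gives the 4'-O-TIPS ether of 8, F5. Mitsunobu reaction of its 5-OH with 3-methylbut-2-en-1-ol (PPh3, DIAD, THF) gives the 5-O-prenyl ether F6. Eu(fod)3 (10 mol%) in CHCl3 at 60 °C, chelated between C4=O and O5, drives the aromatic Claisen shift onto the methoxy-blocked C6 to give the 6-methoxy-6-(2-methylbut-3-en-2-yl)cyclohexa-2,4-dienone F7 (not isolated), which cannot enolise. A Cope shift moves the chain to C8 as the 8-prenyl-cyclohexa-2,5-dienone F8 (not isolated), which tautomerises to the 4'-O-TIPS ether of 12, F9. TBAF/AcOH in THF at 0 °C then gives 12.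

Step 2. The risk is a mixture of 6- and 8-iodides, with some di-iodide. The fallback gives up regiocontrol and inverts the order of the two bond constructions for the 8-iodo isomer; it sets out from 5 and comes back at 12. The separated (2S)-8-iodosakuranetin F10 is coupled with 11 under the Stille conditions of step 5 to give (2S)-8-prenylsakuranetin F11. NIS in MeCN at 0 °C then iodinates the only open A-ring position, C6, to give (2S)-6-iodo-8-prenylsakuranetin F12. The photochemical methoxylation of step 3 converts F12 into 12. The 6-iodo isomer 7 continues through steps 3–5, so both regioisomers converge on 12.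

**Further compounds**
F1 | step 3 | (2S)-4'-O-TBS-6-iodosakuranetin | COc1c(I)c(O)c2c(c1)O[C@H](c1ccc(O[Si](C)(C)C(C)(C)C)cc1)CC2=O
F2 | step 3 | (2S)-4'-O-TBS-6-(pinacolboryl)sakuranetin | COc1c(B3OC(C)(C)C(C)(C)O3)c(O)c2c(c1)O[C@H](c1ccc(O[Si](C)(C)C(C)(C)C)cc1)CC2=O
F3 | step 3 | (2S)-4'-O-TBS-5,6-dihydroxy-7-methoxyflavanone | COc1c(O)c(O)c2c(c1)O[C@H](c1ccc(O[Si](C)(C)C(C)(C)C)cc1)CC2=O
F4 | step 3 | (2S)-4'-O-TBS-5-hydroxy-6,7-dimethoxyflavanone | COc1c(OC)c(O)c2c(c1)O[C@H](c1ccc(O[Si](C)(C)C(C)(C)C)cc1)CC2=O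
F5 | step 5 | (2S)-4'-O-TIPS-5-hydroxy-6,7-dimethoxyflavanone | COc1c(OC)c(O)c2c(c1)O[C@H](c1ccc(O[Si](C(C)C)(C(C)C)C(C)C)cc1)CC2=O
F6 | step 5 | (2S)-4'-O-TIPS-6,7-dimethoxy-5-(3-methylbut-2-enyloxy)flavanone | COc1c(OC)c(OCC=C(C)C)c2c(c1)O[C@H](c1ccc(O[Si](C(C)C)(C(C)C)C(C)C)cc1)CC2=O
F7 | step 5 | (2S)-6,7-dimethoxy-6-(2-methylbut-3-en-2-yl)-2-(4-TIPSO-phenyl)-2,3-dihydro-6H-chromene-4,5-dione (ortho-dienone, both C6 epimers, not isolated) | COC1=CC2=C(C(=O)C1(OC)C(C)(C)C=C)C(=O)C[C@@H](c1ccc(O[Si](C(C)C)(C(C)C)C(C)C)cc1)O2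
F8 | step 5 | (2S)-6,7-dimethoxy-8-(3-methylbut-2-enyl)-2-(4-TIPSO-phenyl)-2,3-dihydro-8H-chromene-4,5-dione (para-dienone, both C8 epimers, not isolated) | COC1=C(OC)C(=O)C2=C(O[C@H](c3ccc(O[Si](C(C)C)(C(C)C)C(C)C)cc3)CC2=O)C1CC=C(C)C
F9 | step 5 | (2S)-4'-O-TIPS-5-hydroxy-6,7-dimethoxy-8-prenylflavanone | COc1c(OC)c(O)c2c(c1CC=C(C)C)O[C@H](c1ccc(O[Si](C(C)C)(C(C)C)C(C)C)cc1)CC2=O
F10 | step 2 | (2S)-8-iodosakuranetin | COc1cc(O)c2c(c1I)O[C@H](c1ccc(O)cc1)CC2=O
F11 | step 2 | (2S)-8-prenylsakuranetin | COc1cc(O)c2c(c1CC=C(C)C)O[C@H](c1ccc(O)cc1)CC2=O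
F12 | step 2 | (2S)-6-iodo-8-prenylsakuranetin | COc1c(I)c(O)c2c(c1CC=C(C)C)O[C@H](c1ccc(O)cc1)CC2=O
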